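**Plan**

Labels: ring A is the α-alkylidene-γ-butyrolactone (O-1, C-2 to C-5), ring B is the butenolide, and the side chain runs from C-1' (alkylidene CH) to C-11' (carbinol C). Retrosynthetic cuts, in order: O–Si at C-11'; then C-5'(sp2)–C-6'(sp3), giving alkenyl iodide 10 (ring A half) and N-acyloxyphthalimide 23, whose acid carries one extra carboxyl carbon on C-6' (ring B half); in 10, the C-3=C-1' and isobutenyl C=C bonds; in 23, the C-6'–C-7' bond ([3,3]) and ring B back to a 3-furyl ring.
Enabling feature: C-4'=C-5'/C-8'=C-9' is a 1,5-diene. C-6' is therefore the CO2H-bearing carbon of a 4-methylalk-4-enoic acid (a Claisen product), and C-5' is the iodinated end of a carboaluminated alkyne. The conjugated C=C bonds of rings A and B are β-carbon-substituted lactone enoates, so they are slow radical acceptors and hard to reduce. Both rings, both stereocentres and all five C=C bonds can thus be in place before the union, and CO2, phthalimide and iodide leave in the event itself.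
Forward order: 1 → 4 (iodo aldehyde); 5 → 9 (ring A, present from the start, becomes a phosphonate); 4 + 9 → 10; 11 → 18 (furan acid) → 22 (ring B made from the furan) → 23; 10 + 23 → 24 → 25.
Stereochemistry: (S)-C-5 comes from chiral-pool lactone 5. (R)-C-11' comes from Ru-catalysed asymmetric transfer hydrogenation. The two (E)-alkenes come from syn-carboalumination and a chair Johnson–Claisen rearrangement. The (Z)-alkylidene comes from a kinetic diaryl phosphonate olefination. The key step creates no stereocentre and keeps every geometry.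

Key step: step 15

Assumption: as read from the SMILES, the exocyclic C=C of ring A has the side chain cis to the lactone C=O and trans to the ring CH2, i.e. (Z). Both chain alkenes are (E), C-5 is (S) and C-11' is (R).

**Step 1**
Reactants: 1 pent-4-yn-1-ol
Product: 3 (E)-5-iodo-4-methylpent-4-en-1-ol, via alkenylalane 2 (not isolated)
Conditions: Me3Al (3 equiv), Cp2ZrCl2 (0.25 equiv), CH2Cl2, 0 °C → rt; then I2, THF, −30 → 0 °C; then aq. K2CO3
Reagents that add atoms: trimethylaluminium C[Al](C)C; iodine II
Why: Negishi zirconium-catalysed carboalumination adds CH3 and Al syn across the terminal alkyne with Al on the terminal carbon, and iodinolysis of the C–Al bond with retention should give only the (E)-alkenyl iodide.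

**Step 2**
Reactants: 3 (E)-5-iodo-4-methylpent-4-en-1-ol
Product: 4 (E)-5-iodo-4-methylpent-4-enal
Conditions: PhI(OAc)2, TEMPO (10 mol %), CH2Cl2, rt
Reagents that add atoms: none
Why: The TEMPO/PhI(OAc)2 (oxoammonium) oxidation of a primary alcohol stops at the aldehyde and does not touch the alkenyl iodide.

**Step 3**
Reactants: 5 (S)-5-(hydroxymethyl)dihydrofuran-2(3H)-one
Product: 6 (S)-5-oxotetrahydrofuran-2-carbaldehyde
Conditions: Dess–Martin periodinane, CH2Cl2, 0 °C → rt; filtration through silica, used crude
Reagents that add atoms: none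
Why: Dess–Martin oxidation runs under neutral, water-free conditions, so the hydration- and enolisation-prone α-acyloxy aldehyde should be obtained with the chiral-pool (S)-centre intact.

**Step 4**
Reactants: 6 (S)-5-oxotetrahydrofuran-2-carbaldehyde
Product: 7 (S)-5-(2-methylprop-1-enyl)dihydrofuran-2(3H)-one
Conditions: i-PrPPh3I, n-BuLi, THF, 0 °C; the ylide solution is added slowly to 6, THF, −78 °C → rt
Reagents that add atoms: isopropyltriphenylphosphonium iodide CC(C)[P+](c1ccccc1)(c1ccccc1)c1ccccc1.[I-]
Why: Wittig olefination with the non-stabilised isopropylidene ylide is far faster at the aldehyde than at the lactone carbonyl, and inverse addition at low temperature keeps free base scarce so that the α-oxy centre should not epimerise.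

**Step 5**
Reactants: 7 (S)-5-(2-methylprop-1-enyl)dihydrofuran-2(3H)-one
Product: 9 diphenyl [(5S)-5-(2-methylprop-1-enyl)-2-oxotetrahydrofuran-3-yl]phosphonate (C-3 epimers), via phosphonite 8 (not isolated)
Conditions: LiN(i-Pr)2, THF, −78 °C; (PhO)2PCl, −78 °C → rt; then t-BuOOH (decane), 0 °C
Reagents that add atoms: diphenyl phosphorochloridite ClP(Oc1ccccc1)Oc1ccccc1; tert-butyl hydroperoxide CC(C)(C)OO
Why: The lactone lithium enolate attacks the soft trivalent phosphorus chloride through carbon (enolate C-phosphinylation) and oxidation of 8 at phosphorus gives the α-phosphono lactone, whose new C-3 centre is lost in step 6 and so is irrelevant.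

**Step 6**
Reactants: 9 diphenyl [(5S)-5-(2-methylprop-1-enyl)-2-oxotetrahydrofuran-3-yl]phosphonate; 4 (E)-5-iodo-4-methylpent-4-enal
Product: 10 (3Z,5S)-3-[(4E)-5-iodo-4-methylpent-4-enylidene]-5-(2-methylprop-1-enyl)dihydrofuran-2(3H)-one
Conditions: KN(SiMe3)2, 18-crown-6, THF, −78 °C; then 4, −78 → −20 °C
Reagents that add atoms: none
Why: In the diaryl phosphonate (Ando) variant of the Horner–Wadsworth–Emmons reaction the electron-poor aryloxy groups make collapse of the first-formed adduct faster than its reversal, which with α-substituted phosphonoacetates places the aldehyde chain cis to the ester carbonyl, here the (Z)-alkylidene lactone, while the alkenyl iodide and C-5 are spectators.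

**Step 7**
Reactants: 11 ethyl 3-(furan-3-yl)-3-oxopropanoate
Product: 12 ethyl (R)-3-(furan-3-yl)-3-hydroxypropanoate
Conditions: RuCl(p-cymene)[(R,R)-TsDPEN] (1 mol %), HCO2H–Et3N (5:2), 30 °C
Reagents that add atoms: none
Why: Noyori–Ikariya asymmetric transfer hydrogenation delivers hydride to one face of the heteroaryl ketone through its CH/π-organised six-membered transition state, and the (R,R)-catalyst should give the (R)-carbinol by analogy with aryl β-keto esters.

**Step 8**
Reactants: 12 ethyl (R)-3-(furan-3-yl)-3-hydroxypropanoate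
Product: 13 ethyl (R)-3-(tert-butyldimethylsilyloxy)-3-(furan-3-yl)propanoate
Conditions: TBSCl, imidazole, DMF, rt
Reagents that add atoms: tert-butyldimethylsilyl chloride CC(C)(C)[Si](C)(C)Cl
Why: Standard silylation of a secondary alcohol gives a TBS ether that masks the carbinol through the hydride, Grignard, Claisen, oxidation and coupling steps.

**Step 9**
Reactants: 13 ethyl (R)-3-(tert-butyldimethylsilyloxy)-3-(furan-3-yl)propanoate
Product: 14 (R)-3-(tert-butyldimethylsilyloxy)-3-(furan-3-yl)propanal
Conditions: i-Bu2AlH (1.1 equiv), CH2Cl2, −78 °C; then MeOH, aq. potassium sodium tartrate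
Reagents that add atoms: none
Why: Partial ester reduction with i-Bu2AlH at −78 °C stops at the tetrahedral aluminium hemiacetal, which releases the aldehyde only on work-up.

**Step 10**
Reactants: 14 (R)-3-(tert-butyldimethylsilyloxy)-3-(furan-3-yl)propanal
Product: 15 (5R)-5-(tert-butyldimethylsilyloxy)-5-(furan-3-yl)-2-methylpent-1-en-3-ol (both C-3 epimers)
Conditions: isopropenylmagnesium bromide, THF, −78 → −20 °C; then aq. NH4Cl at low temperature
Reagents that add atoms: isopropenylmagnesium bromide C=C(C)[Mg]Br
Why: 1,2-Addition of the alkenyl Grignard reagent gives the 2-methylallylic alcohol needed for the rearrangement, and because the new carbinol centre is destroyed in step 11 both epimers are used.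

**Step 11**
Reactants: 15 (5R)-5-(tert-butyldimethylsilyloxy)-5-(furan-3-yl)-2-methylpent-1-en-3-ol
Product: 17 ethyl (4E,7R)-7-(tert-butyldimethylsilyloxy)-7-(furan-3-yl)-4-methylhept-4-enoate, via ketene acetal 16 (not isolated)
Conditions: MeC(OEt)3 (excess), EtCO2H (cat.), 140 °C, EtOH distilled off
Reagents that add atoms: triethyl orthoacetate CC(OCC)(OCC)OCC
Why: In the Johnson orthoester Claisen rearrangement ketene acetal 16 reacts through a chair with the carbinol substituent equatorial, which avoids the 1,3-diaxial contact with the ethoxy group, so both epimers should converge on the (E)-trisubstituted alkene of the 4-methylalk-4-enoate.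

**Step 12**
Reactants: 17 ethyl (4E,7R)-7-(tert-butyldimethylsilyloxy)-7-(furan-3-yl)-4-methylhept-4-enoate
Product: 18 (4E,7R)-7-(tert-butyldimethylsilyloxy)-7-(furan-3-yl)-4-methylhept-4-enoic acid
Conditions: LiOH, THF–H2O, rt; then 1 M HCl to pH 4
Reagents that add atoms: lithium hydroxide [Li+].[OH-]
Why: Saponification of the unhindered ethyl ester leaves the furan, the TBS ether and the alkene untouched.

**Step 13**
Reactants: 18 (4E,7R)-7-(tert-butyldimethylsilyloxy)-7-(furan-3-yl)-4-methylhept-4-enoic acid
Product: 22 (4E,7R)-7-(tert-butyldimethylsilyloxy)-4-methyl-7-(5-oxo-2,5-dihydrofuran-3-yl)hept-4-enoic acid, via endoperoxide 19 (not isolated), via hydroxybutenolide 20 (not isolated), via hydroxy acid 21 (not isolated)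
Conditions: O2, visible light, tetraphenylporphyrin (cat.), i-Pr2NEt (excess), CH2Cl2, −78 °C → rt; then EtOH, NaBH4, 0 °C; then 1 M HCl, 0 °C
Reagents that add atoms: oxygen O=O
Why: Singlet oxygen adds [4+2] to the furan much faster than it undergoes the ene reaction with the single trisubstituted alkene, the hindered base opens 19 (Kornblum–DeLaMare) by removing the bridgehead H remote from the side chain to give the 4-substituted 5-hydroxybutenolide 20, and NaBH4 reduces its open aldehyde form to 21, which closes to ring B on acidification without involving C-11'.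

**Step 14**
Reactants: 22 (4E,7R)-7-(tert-butyldimethylsilyloxy)-4-methyl-7-(5-oxo-2,5-dihydrofuran-3-yl)hept-4-enoic acid
Product: 23 1,3-dioxoisoindolin-2-yl (4E,7R)-7-(tert-butyldimethylsilyloxy)-4-methyl-7-(5-oxo-2,5-dihydrofuran-3-yl)hept-4-enoate
Conditions: N-hydroxyphthalimide, N,N'-diisopropylcarbodiimide, DMAP (cat.), CH2Cl2, rt
Reagents that add atoms: N-hydroxyphthalimide O=C1c2ccccc2C(=O)N1O
Why: Carbodiimide (Steglich-type) esterification with the acidic N–OH nucleophile gives the redox-active ester under neutral conditions that leave ring B and the TBS ether alone.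

**Step 15**
Reactants: 10 (3Z,5S)-3-[(4E)-5-iodo-4-methylpent-4-enylidene]-5-(2-methylprop-1-enyl)dihydrofuran-2(3H)-one; 23 1,3-dioxoisoindolin-2-yl (4E,7R)-7-(tert-butyldimethylsilyloxy)-4-methyl-7-(5-oxo-2,5-dihydrofuran-3-yl)hept-4-enoate
Product: 24 (3Z,5S)-3-[(4E,8E,11R)-11-(tert-butyldimethylsilyloxy)-4,8-dimethyl-11-(5-oxo-2,5-dihydrofuran-3-yl)undeca-4,8-dienylidene]-5-(2-methylprop-1-enyl)dihydrofuran-2(3H)-one
Conditions: 10 (1 equiv), 23 (1.5 equiv), NiCl2·6H2O (20 mol %), 2,2'-bipyridine (20 mol %), AgNO3 (0.3 equiv), LiCl, DMF, undivided cell, Mg anode, reticulated vitreous carbon cathode, constant current, rt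
Reagents that add atoms: none
Why: At the cathode (bpy)NiCl2 is reduced to low-valent nickel, which inserts into the C-5'–I bond of 10 with retention, while single-electron transfer to 23 (from low-valent nickel or from the silver layer plated on the cathode from AgNO3) cleaves the N–O bond and expels phthalimide anion and CO2 to leave the primary C-6' radical; capture of this radical by the divalent alkenylnickel species and reductive elimination from trivalent nickel forge C-5'–C-6', and the Mg anode supplies the two electrons. The closest known reaction type is the nickel-electrocatalytic decarboxylative alkenylation of redox-active esters with alkenyl iodides, which is established for joining (E)-2-methylalk-1-enyl iodides to esters of 4-methylalk-4-enoic acids in 1,5-polyene assembly. No ring is closed and no stereocentre is formed; C-5 and C-11' are remote spectators, and the C-4'=C-5' geometry is kept because insertion and reductive elimination at sp2 carbon are stereoretentive. Chemoselective electron transfer is needed and is secured because rings A and B are plain enoate-type lactones that accept an electron only at a distinctly more negative potential than nickel or the N-acyloxyphthalimide. Capture by nickel must beat radical side reactions, and it should, because the acceptor carbons C-1' (ring A) and C-4 (ring B) each carry a carbon substituent and the only cyclisation open to the homoallyl radical (3-exo onto C-8') is slow, reversible and constitutionally degenerate. Insertion into C–I must beat ionisation of the allylic C-5–O bond of ring A, which the high reactivity of the alkenyl iodide and the poor ligand quality of the trisubstituted isobutenyl alkene should ensure.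

**Step 16**
Reactants: 24 (3Z,5S)-3-[(4E,8E,11R)-11-(tert-butyldimethylsilyloxy)-4,8-dimethyl-11-(5-oxo-2,5-dihydrofuran-3-yl)undeca-4,8-dienylidene]-5-(2-methylprop-1-enyl)dihydrofuran-2(3H)-one
Product: 25 (3Z,5S)-3-[(4E,8E,11R)-11-hydroxy-4,8-dimethyl-11-(5-oxo-2,5-dihydrofuran-3-yl)undeca-4,8-dienylidene]-5-(2-methylprop-1-enyl)dihydrofuran-2(3H)-one (target)
Conditions: HF·pyridine, pyridine, THF, 0 °C → rt
Reagents that add atoms: none
Why: Fluoride-driven Si–O cleavage under buffered, weakly acidic conditions avoids base-induced isomerisation of ring B and of the (Z)-alkylidene unit as well as ionisation of the allylic C-5–O bond of ring A.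

**Compound list**

1 | pent-4-yn-1-ol | C#CCCCO | starting material
2 | dimethylaluminium (E)-5-(dimethylalumanyl)-4-methylpent-4-en-1-olate (alkenylalane, not isolated) | C[Al](C)OCCC/C(C)=C/[Al](C)C | intermediate
3 | (E)-5-iodo-4-methylpent-4-en-1-ol | OCCC/C(C)=C/I | intermediate
4 | (E)-5-iodo-4-methylpent-4-enal | O=CCC/C(C)=C/I | intermediate
5 | (S)-5-(hydroxymethyl)dihydrofuran-2(3H)-one | OC[C@@H]1CCC(=O)O1 | starting material
6 | (S)-5-oxotetrahydrofuran-2-carbaldehyde | O=C[C@@H]1CCC(=O)O1 | intermediate
7 | (S)-5-(2-methylprop-1-enyl)dihydrofuran-2(3H)-one | CC(C)=C[C@@H]1CCC(=O)O1 | intermediate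
8 | diphenyl [(5S)-5-(2-methylprop-1-enyl)-2-oxotetrahydrofuran-3-yl]phosphonite (not isolated) | CC(C)=C[C@@H]1CC(P(Oc2ccccc2)Oc2ccccc2)C(=O)O1 | intermediate
9 | diphenyl [(5S)-5-(2-methylprop-1-enyl)-2-oxotetrahydrofuran-3-yl]phosphonate (C-3 epimers) | CC(C)=C[C@@H]1CC(P(=O)(Oc2ccccc2)Oc2ccccc2)C(=O)O1 | intermediate
10 | (3Z,5S)-3-[(4E)-5-iodo-4-methylpent-4-enylidene]-5-(2-methylprop-1-enyl)dihydrofuran-2(3H)-one | CC(C)=C[C@@H]1C/C(=C/CC/C(C)=C/I)C(=O)O1 | intermediate
11 | ethyl 3-(furan-3-yl)-3-oxopropanoate | CCOC(=O)CC(=O)c1ccoc1 | starting material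
12 | ethyl (R)-3-(furan-3-yl)-3-hydroxypropanoate | CCOC(=O)C[C@@H](O)c1ccoc1 | intermediate
13 | ethyl (R)-3-(tert-butyldimethylsilyloxy)-3-(furan-3-yl)propanoate | CCOC(=O)C[C@@H](O[Si](C)(C)C(C)(C)C)c1ccoc1 | intermediate
14 | (R)-3-(tert-butyldimethylsilyloxy)-3-(furan-3-yl)propanal | O=CC[C@@H](O[Si](C)(C)C(C)(C)C)c1ccoc1 | intermediate
15 | (5R)-5-(tert-butyldimethylsilyloxy)-5-(furan-3-yl)-2-methylpent-1-en-3-ol (both C-3 epimers) | C=C(C)C(O)C[C@@H](O[Si](C)(C)C(C)(C)C)c1ccoc1 | intermediate
16 | mixed ethyl ketene acetal of 15 (not isolated) | C=C(OCC)OC(C[C@@H](O[Si](C)(C)C(C)(C)C)c1ccoc1)C(C)=C | intermediate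
17 | ethyl (4E,7R)-7-(tert-butyldimethylsilyloxy)-7-(furan-3-yl)-4-methylhept-4-enoate | CCOC(=O)CC/C(C)=C/C[C@@H](O[Si](C)(C)C(C)(C)C)c1ccoc1 | intermediate
18 | (4E,7R)-7-(tert-butyldimethylsilyloxy)-7-(furan-3-yl)-4-methylhept-4-enoic acid | OC(=O)CC/C(C)=C/C[C@@H](O[Si](C)(C)C(C)(C)C)c1ccoc1 | intermediate
19 | furan 2,5-endoperoxide of 18 (not isolated) | OC(=O)CC/C(C)=C/C[C@@H](O[Si](C)(C)C(C)(C)C)C1=CC2OOC1O2 | intermediate
20 | (4E,7R)-7-(tert-butyldimethylsilyloxy)-7-(2-hydroxy-5-oxo-2,5-dihydrofuran-3-yl)-4-methylhept-4-enoic acid (hemiacetal epimers, not isolated) | OC(=O)CC/C(C)=C/C[C@@H](O[Si](C)(C)C(C)(C)C)C1=CC(=O)OC1O | intermediate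
21 | ring-opened 3-(hydroxymethyl)alk-2-enedioic acid formed from 20, CH2OH cis to CO2H (not isolated) | OC(=O)CC/C(C)=C/C[C@@H](O[Si](C)(C)C(C)(C)C)/C(CO)=C/C(=O)O | intermediate
22 | (4E,7R)-7-(tert-butyldimethylsilyloxy)-4-methyl-7-(5-oxo-2,5-dihydrofuran-3-yl)hept-4-enoic acid | OC(=O)CC/C(C)=C/C[C@@H](O[Si](C)(C)C(C)(C)C)C1=CC(=O)OC1 | intermediate
23 | 1,3-dioxoisoindolin-2-yl (4E,7R)-7-(tert-butyldimethylsilyloxy)-4-methyl-7-(5-oxo-2,5-dihydrofuran-3-yl)hept-4-enoate | O=C(CC/C(C)=C/C[C@@H](O[Si](C)(C)C(C)(C)C)C1=CC(=O)OC1)ON1C(=O)c2ccccc2C1=O | intermediate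
24 | TBS ether of the target at C-11' | CC(C)=C[C@@H]1C/C(=C/CC/C(C)=C/CC/C(C)=C/C[C@@H](O[Si](C)(C)C(C)(C)C)C2=CC(=O)OC2)C(=O)O1 | intermediate
25 | (3Z,5S)-3-[(4E,8E,11R)-11-hydroxy-4,8-dimethyl-11-(5-oxo-2,5-dihydrofuran-3-yl)undeca-4,8-dienylidene]-5-(2-methylprop-1-enyl)dihydrofuran-2(3H)-one | CC(C)=C[C@@H]1C/C(=C/CC/C(C)=C/CC/C(C)=C/C[C@@H](O)C2=CC(=O)OC2)C(=O)O1 | target

**Step count and risks**

Total step count: 16. Longest linear sequence: 10 steps (steps 7 to 16, from 11).

Steps most likely to fail:

**Step 15.** The primary radical may be lost to hydrogen abstraction, dimerisation or conjugate addition to ring A before nickel captures it. Low-valent nickel may ionise the allylic C-5–O bond of ring A. Reversible conjugate addition of phthalimide anion may erode the Z geometry. The fallback replaces radical capture by a two-electron cross-coupling and sets out from acid 22. Acid 22 is condensed with N-hydroxypyridine-2-thione (DCC, CH2Cl2, dark) to the Barton ester F1. Visible-light photolysis in the presence of CHI3 (Barton iododecarboxylation, which uses no electrophilic iodine that could iodolactonise the γ,δ-unsaturated acid) gives the primary iodide F2. Zinc insertion (Zn dust, LiCl, THF) gives the alkylzinc iodide F3. A Negishi coupling of this reagent with 10 (PdCl2(dppf), THF, rt) comes back to the route at 24.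

**Step 6.** The kinetic preference for the Z olefin may be weak because the ring ties the ester back, or the product may drift to the more stable E geometry by reversible addition. The fallback replaces kinetic olefination by a stereospecific elimination and sets out from lactone 7. Its lithium enolate (LiN(i-Pr)2, THF, −78 °C) is an E(O)-enolate by ring constraint. It is added to aldehyde 4 and should give, through the closed Zimmerman–Traxler transition state and attack anti to the C-5 substituent, mainly the anti aldol F4, which is separated from the syn isomers. Mesylation (MsCl, Et3N, CH2Cl2, 0 °C) gives the mesylate F5. Anti-periplanar E2 elimination (DBU, toluene, 0 °C) of this anti isomer places C-2' cis to the lactone carbonyl and comes back to the route at 10.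

**Step 5.** The enolate may attack through oxygen instead of carbon, a second enolate may displace phenoxide at phosphorus, or proton transfer between product and enolate may stall the conversion. The fallback reverses the polarity at C-3 and sets out from 7. Enolate bromination (LiN(SiMe3)2, THF, −78 °C; BrCCl2CCl2Br) gives the α-bromo lactone F6. Michaelis–Becker substitution with diphenyl phosphite (Et3N, CH2Cl2, 0 °C → rt) comes back to the route at 9.

**Further compounds**

F1 | step 15 | 2-thioxopyridin-1(2H)-yl (4E,7R)-7-(tert-butyldimethylsilyloxy)-4-methyl-7-(5-oxo-2,5-dihydrofuran-3-yl)hept-4-enoate | O=C(CC/C(C)=C/C[C@@H](O[Si](C)(C)C(C)(C)C)C1=CC(=O)OC1)ON1C=CC=CC1=S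
F2 | step 15 | (R)-4-[(3E)-1-(tert-butyldimethylsilyloxy)-6-iodo-4-methylhex-3-enyl]furan-2(5H)-one | ICC/C(C)=C/C[C@@H](O[Si](C)(C)C(C)(C)C)C1=CC(=O)OC1
F3 | step 15 | [(3E,6R)-6-(tert-butyldimethylsilyloxy)-3-methyl-6-(5-oxo-2,5-dihydrofuran-3-yl)hex-3-enyl]zinc iodide | I[Zn]CC/C(C)=C/C[C@@H](O[Si](C)(C)C(C)(C)C)C1=CC(=O)OC1
F4 | step 6 | (3S,5S)-3-[(1S,4E)-1-hydroxy-5-iodo-4-methylpent-4-enyl]-5-(2-methylprop-1-enyl)dihydrofuran-2(3H)-one | CC(C)=C[C@@H]1C[C@@H]([C@@H](O)CC/C(C)=C/I)C(=O)O1
F5 | step 6 | (1S,4E)-5-iodo-4-methyl-1-[(3S,5S)-5-(2-methylprop-1-enyl)-2-oxotetrahydrofuran-3-yl]pent-4-enyl methanesulfonate | CC(C)=C[C@@H]1C[C@@H]([C@@H](OS(C)(=O)=O)CC/C(C)=C/I)C(=O)O1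
F6 | step 5 | (5S)-3-bromo-5-(2-methylprop-1-enyl)dihydrofuran-2(3H)-one (C-3 epimers) | CC(C)=C[C@@H]1CC(Br)C(=O)O1
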